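**Plan**

- Cuts (carotane numbering): the C6–O ester bond; the C6–C7 bond of the seven-membered ring B (a dienal hydroacylation in reverse); the C4–isopropyl bond; and, in one operation, C1–C10 and C5–C6 on the five-membered ring A.
- Enabling feature: quaternary C1 and ring-fusion C5 are the β- and α-carbons of a ring A cyclopentanone whose carbonyl carbon is C4. Ring A can therefore be 3-methylcyclopent-2-enone, C10–C9–C8(Me)–C7 a dienyl nucleophile and C6 formaldehyde.
- Forward: ring A is bought. One copper-catalysed operation adds the dienyl group to C1 and traps the enolate at C5 with formaldehyde. Isopropyl is then added to C4. Ring B closes last by rhodium-catalysed C6–C7 bond formation, which leaves C8=C9 in place. Reduction at C6 and salicyloylation finish.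
- Stereochemistry: C1 from the chiral carbene–copper catalyst; C5 from aldol trapping anti to the dienyl group; C4 from isopropyl attack anti to the C5 side chain; C6 from hydride delivered by the C4 hydroxyl.

Key step: step 2

Remark: carotane numbering is used for all intermediates (C1 methyl-bearing quaternary carbon, C4 carbinol carbon, C5 ring-fusion CH, C6 ester carbon, C7 CH2, C8=C9 with methyl on C8, C10 CH2). The target is taken as drawn: 1R,4R,5S,6S, trans-fused. Formaldehyde is used as the anhydrous monomer obtained by cracking paraformaldehyde.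

**Route**

Step 1
Reactants: 1 2-methylbut-1-en-3-yne
Product: 2 (E)-diisobutyl(3-methylbuta-1,3-dien-1-yl)alane
Conditions: iBu2AlH (1.0 equiv), hexane, 0 → 50 °C, sealed vessel; solution used as such
Reagents that add atoms: diisobutylaluminium hydride, CC(C)C[AlH]CC(C)C
Why: Hydroalumination of a terminal alkyne is a syn addition that places aluminium on the terminal carbon, so the (E)-alkenylalane should form while the 1,1-disubstituted alkene, far less reactive toward the Al–H bond, is left alone.

Step 2
Reactants: 2 (E)-diisobutyl(3-methylbuta-1,3-dien-1-yl)alane; 3 3-methylcyclopent-2-en-1-one; 4 formaldehyde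
Product: 6 (2S,3R)-2-(hydroxymethyl)-3-methyl-3-[(1E)-3-methylbuta-1,3-dien-1-yl]cyclopentan-1-one, via diisobutylaluminium enolate 5 (not isolated)
Conditions: Cu(OTf)2 (5 mol %), enantiopure sulfonate-bearing imidazolinium salt derived from 1,2-diphenylethylenediamine (carbene precursor, 5.5 mol %), 2 (1.2 equiv), THF/hexane, −30 °C; then CH2O monomer (excess) in THF, −78 → −40 °C; aq. potassium sodium tartrate
Reagents that add atoms: none
Why: The alane deprotonates the imidazolinium salt and reduces Cu(OTf)2 to monovalent copper, the dienyl group passes from aluminium to the chiral carbene–copper centre, and this species adds it to the β-carbon of enone 3 (C1–C10 bond) to leave aluminium enolate 5, which then attacks formaldehyde through carbon in a closed aldol transition state (C5–C6 bond) before aqueous work-up releases 6. The closest known reaction type is the carbene–copper-catalysed enantioselective conjugate addition of alkenylaluminium reagents to β-methyl cyclic enones with trapping of the aluminium enolate by an aldehyde. No ring is closed. C1 is set by the catalyst, which distinguishes the enantiotopic faces of the flat enone (the ligand antipode that leads to 3R is used), and C5 by the substrate, since formaldehyde should reach the enolate carbon on the face turned away from the extended dienyl arm of the neighbouring quaternary carbon, that is syn to the methyl group. The step needs 1,4- rather than 1,2-addition and transfer of the sp2 group rather than isobutyl, both secured by copper catalysis, and a single C-hydroxymethylation, secured by the oxophilic aluminium enolate, the low temperature and the use of anhydrous monomeric formaldehyde. Because methyl and alkenyl differ only moderately in size, any C5 epimer is to be removed by chromatography at 6 or 7.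

Step 3
Reactants: 6 (2S,3R)-2-(hydroxymethyl)-3-methyl-3-[(1E)-3-methylbuta-1,3-dien-1-yl]cyclopentan-1-one
Product: 7 (2S,3R)-2-{[tert-butyl(dimethyl)silyl]oxymethyl}-3-methyl-3-[(1E)-3-methylbuta-1,3-dien-1-yl]cyclopentan-1-one
Conditions: TBSCl, imidazole, DMF, 0 °C
Reagents that add atoms: tert-butyldimethylsilyl chloride, CC(C)(C)[Si](C)(C)Cl
Why: Imidazole-promoted silylation of a primary alcohol is fast and mild enough that neither retro-aldol cleavage, β-elimination nor epimerisation at C5 should intervene, and it removes the acidic proton before the organometallic addition.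

Step 4
Reactants: 7 (2S,3R)-2-{[tert-butyl(dimethyl)silyl]oxymethyl}-3-methyl-3-[(1E)-3-methylbuta-1,3-dien-1-yl]cyclopentan-1-one
Product: 8 (1R,2S,3R)-2-{[tert-butyl(dimethyl)silyl]oxymethyl}-3-methyl-3-[(1E)-3-methylbuta-1,3-dien-1-yl]-1-(propan-2-yl)cyclopentan-1-ol
Conditions: iPrMgCl (3 equiv), anhydrous CeCl3 (3 equiv), THF, −78 → −20 °C; aq. NH4Cl
Reagents that add atoms: isopropylmagnesium chloride, CC(C)[Mg]Cl
Why: The weakly basic organocerium reagent adds a secondary alkyl group to an enolisable α-branched ketone (organocerium carbonyl addition) without enolisation, β-hydride reduction or loss of the β-silyloxy group, and it should attack C4 on the ring face opposite the adjacent C5 silyloxymethyl group, which places the new hydroxyl cis to that side chain (4R).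

Step 5
Reactants: 8 (1R,2S,3R)-2-{[tert-butyl(dimethyl)silyl]oxymethyl}-3-methyl-3-[(1E)-3-methylbuta-1,3-dien-1-yl]-1-(propan-2-yl)cyclopentan-1-ol
Product: 9 (1R,2S,3R)-2-(hydroxymethyl)-3-methyl-3-[(1E)-3-methylbuta-1,3-dien-1-yl]-1-(propan-2-yl)cyclopentan-1-ol
Conditions: Bu4NF, THF, 0 °C → rt; water
Reagents that add atoms: none
Why: Fluoride-induced desilylation cleaves the primary silyl ether through Si–F bond formation and touches neither the tertiary alcohol nor the diene.

Step 6
Reactants: 9 (1R,2S,3R)-2-(hydroxymethyl)-3-methyl-3-[(1E)-3-methylbuta-1,3-dien-1-yl]-1-(propan-2-yl)cyclopentan-1-ol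
Product: 10 (1R,2R,5R)-2-hydroxy-5-methyl-5-[(1E)-3-methylbuta-1,3-dien-1-yl]-2-(propan-2-yl)cyclopentane-1-carbaldehyde
Conditions: TEMPO (10 mol %), PhI(OAc)2 (1.1 equiv), CH2Cl2, rt; used without chromatography
Reagents that add atoms: none
Why: The oxoammonium-mediated oxidation is selective for the primary alcohol and stops at the aldehyde, its near-neutral medium should spare the β-hydroxy aldehyde from dehydration and retro-aldol cleavage, and C5, now α to the formyl group, already has its more stable configuration with the formyl group trans to both isopropyl and the dienyl group.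

Step 7
Reactants: 10 (1R,2R,5R)-2-hydroxy-5-methyl-5-[(1E)-3-methylbuta-1,3-dien-1-yl]-2-(propan-2-yl)cyclopentane-1-carbaldehyde
Product: 11 (3R,3aR,8aR)-3-hydroxy-6,8a-dimethyl-3-(propan-2-yl)-1,2,3,3a,8,8a-hexahydroazulen-4(5H)-one
Conditions: [Rh(dppe)]ClO4 (10 mol %, made from [Rh(nbd)(dppe)]ClO4 and H2), ClCH2CH2Cl, 65 °C
Reagents that add atoms: none
Why: In this intramolecular hydroacylation of a 4,6-dienal by cationic monovalent rhodium, oxidative addition of the formyl C–H bond, hydride transfer to C10 to give an acyl(η3-allyl)rhodium species and reductive elimination at the allyl terminus C7 close the seven-membered ring B as the β,γ-unsaturated ketone with C8=C9 in place, the alternative closure at C9 being disfavoured because it would give a trans-fused bicyclo[3.3.0]octanone, and no stereocentre is created while C5 is retained.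

Step 8
Reactants: 11 (3R,3aR,8aR)-3-hydroxy-6,8a-dimethyl-3-(propan-2-yl)-1,2,3,3a,8,8a-hexahydroazulen-4(5H)-one
Product: 12 (3R,3aS,4S,8aR)-6,8a-dimethyl-3-(propan-2-yl)-1,2,3,3a,4,5,8,8a-octahydroazulene-3,4-diol
Conditions: Me4NBH(OAc)3 (5 equiv), MeCN/AcOH, −30 → 0 °C; aq. potassium sodium tartrate
Reagents that add atoms: none
Why: In this Evans–Saksena reduction the C4 hydroxyl exchanges an acetate on boron and the resulting alkoxyborohydride should deliver hydride within the molecule to the face of the C6 carbonyl that is syn to C4, which gives the C6 hydroxyl cis to H5 (6S), while the acidic medium avoids enolisation at C5 and retro-aldol cleavage and the reagent does not reduce a ketone that lacks the directing group.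

Step 9
Reactants: 12 (3R,3aS,4S,8aR)-6,8a-dimethyl-3-(propan-2-yl)-1,2,3,3a,4,5,8,8a-octahydroazulene-3,4-diol; 13 O-acetylsalicyloyl chloride
Product: 14 [(3R,3aS,4S,8aR)-3-hydroxy-6,8a-dimethyl-3-(propan-2-yl)-1,2,3,3a,4,5,8,8a-octahydroazulen-4-yl] 2-(acetyloxy)benzoate
Conditions: 13 (1.5 equiv), pyridine, DMAP (catalytic), CH2Cl2, 0 °C → rt
Reagents that add atoms: none
Why: DMAP-catalysed acylation by an acid chloride esterifies the secondary C6 hydroxyl, whereas the hindered tertiary C4 hydroxyl does not react, and the acetate keeps the phenol from competing.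

Step 10
Reactants: 14 [(3R,3aS,4S,8aR)-3-hydroxy-6,8a-dimethyl-3-(propan-2-yl)-1,2,3,3a,4,5,8,8a-octahydroazulen-4-yl] 2-(acetyloxy)benzoate
Product: 15 [(3R,3aS,4S,8aR)-3-hydroxy-6,8a-dimethyl-3-(propan-2-yl)-1,2,3,3a,4,5,8,8a-octahydroazulen-4-yl] 2-hydroxybenzoate
Conditions: pyrrolidine (3 equiv), CH2Cl2, 0 °C → rt
Reagents that add atoms: none
Why: Aminolysis of the activated aryl acetate is much faster than attack on the hindered secondary alkyl benzoate, so this chemoselective deacetylation should free the phenol alone, after which the ortho-hydroxyl deactivates the salicylate by hydrogen bonding.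

**Compound list**

1 | 2-methylbut-1-en-3-yne | C=C(C)C#C | starting material
2 | (E)-diisobutyl(3-methylbuta-1,3-dien-1-yl)alane | CC(C)C[Al](CC(C)C)/C=C/C(C)=C | intermediate
3 | 3-methylcyclopent-2-en-1-one | CC1=CC(=O)CC1 | starting material
4 | formaldehyde | C=O | starting material
5 | diisobutylaluminium (R)-3-methyl-3-[(1E)-3-methylbuta-1,3-dien-1-yl]cyclopent-1-en-1-olate | C=C(C)/C=C/[C@@]1(C)CCC(O[Al](CC(C)C)CC(C)C)=C1 | intermediate
6 | (2S,3R)-2-(hydroxymethyl)-3-methyl-3-[(1E)-3-methylbuta-1,3-dien-1-yl]cyclopentan-1-one | C=C(C)/C=C/[C@@]1(C)CCC(=O)[C@@H]1CO | intermediate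
7 | (2S,3R)-2-{[tert-butyl(dimethyl)silyl]oxymethyl}-3-methyl-3-[(1E)-3-methylbuta-1,3-dien-1-yl]cyclopentan-1-one | C=C(C)/C=C/[C@@]1(C)CCC(=O)[C@@H]1CO[Si](C)(C)C(C)(C)C | intermediate
8 | (1R,2S,3R)-2-{[tert-butyl(dimethyl)silyl]oxymethyl}-3-methyl-3-[(1E)-3-methylbuta-1,3-dien-1-yl]-1-(propan-2-yl)cyclopentan-1-ol | C=C(C)/C=C/[C@@]1(C)CC[C@@](O)(C(C)C)[C@@H]1CO[Si](C)(C)C(C)(C)C | intermediate
9 | (1R,2S,3R)-2-(hydroxymethyl)-3-methyl-3-[(1E)-3-methylbuta-1,3-dien-1-yl]-1-(propan-2-yl)cyclopentan-1-ol | C=C(C)/C=C/[C@@]1(C)CC[C@@](O)(C(C)C)[C@@H]1CO | intermediate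
10 | (1R,2R,5R)-2-hydroxy-5-methyl-5-[(1E)-3-methylbuta-1,3-dien-1-yl]-2-(propan-2-yl)cyclopentane-1-carbaldehyde | C=C(C)/C=C/[C@@]1(C)CC[C@@](O)(C(C)C)[C@@H]1C=O | intermediate
11 | (3R,3aR,8aR)-3-hydroxy-6,8a-dimethyl-3-(propan-2-yl)-1,2,3,3a,8,8a-hexahydroazulen-4(5H)-one (trans-fused) | CC1=CC[C@@]2(C)CC[C@@](O)(C(C)C)[C@@H]2C(=O)C1 | intermediate
12 | (3R,3aS,4S,8aR)-6,8a-dimethyl-3-(propan-2-yl)-1,2,3,3a,4,5,8,8a-octahydroazulene-3,4-diol | CC1=CC[C@@]2(C)CC[C@@](O)(C(C)C)[C@@H]2[C@@H](O)C1 | intermediate
13 | O-acetylsalicyloyl chloride | CC(=O)Oc1ccccc1C(Cl)=O | starting material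
14 | [(3R,3aS,4S,8aR)-3-hydroxy-6,8a-dimethyl-3-(propan-2-yl)-1,2,3,3a,4,5,8,8a-octahydroazulen-4-yl] 2-(acetyloxy)benzoate | CC1=CC[C@@]2(C)CC[C@@](O)(C(C)C)[C@@H]2[C@@H](OC(=O)c2ccccc2OC(C)=O)C1 | intermediate
15 | [(3R,3aS,4S,8aR)-3-hydroxy-6,8a-dimethyl-3-(propan-2-yl)-1,2,3,3a,4,5,8,8a-octahydroazulen-4-yl] 2-hydroxybenzoate | CC1=CC[C@@]2(C)CC[C@@](O)(C(C)C)[C@@H]2[C@@H](OC(=O)c2ccccc2O)C1 | target

**Count**

Total steps: 10. Longest linear sequence: 10 steps (1 to 15).

**Steps most likely to fail**

Step 2. The methyl and dienyl groups on C1 may not differentiate the two faces of the enolate well enough during the aldol trapping, and the enantioselectivity of the dienyl transfer to a five-membered enone may fall short; formaldehyde may also oligomerise before the enolate reacts. The fallback separates the two bond formations and puts C5 under catalyst control. Setting out from 2 and 3, the same copper-catalysed conjugate addition is quenched with Et3SiOTf to give the triethylsilyl enol ether F1. F1 is then hydroxymethylated with aqueous formaldehyde under Sc(OTf)3 and an enantiopure 2,2'-bipyridine diol ligand (aqueous Mukaiyama aldol), with the ligand antipode chosen to deliver the hydroxymethyl group syn to the C1 methyl. This comes back to the route at 6.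

Step 7. The acylrhodium hydride may lose CO, the C8=C9 alkene may drift into conjugation with the ketone, or the β-hydroxy aldehyde may dehydrate under the Lewis-acidic cationic complex. The fallback closes ring B by olefin metathesis at C8=C9 instead. Setting out from 10, Barbier methallylation (2-methylallyl bromide, indium powder, THF/H2O) gives the homoallylic alcohol F2 as C6 epimers. Dissolving-metal 1,4-reduction of the diene (Na, liquid NH3, tBuOH, −78 °C) turns the dienyl group into a prenyl group in the diene-diol F3. Ring-closing metathesis with the second-generation Grubbs catalyst (toluene, 80 °C) gives the cycloheptenol F4; the ring carbons C7 and C8 then stem from the methallyl unit. Dess–Martin oxidation of the secondary alcohol comes back to the route at 11.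

Step 8. Ligand exchange at the hindered tertiary C4 hydroxyl may be too slow for internal delivery, so that hydride arrives from the more open face (syn to H5) and gives the wrong C6 configuration. The fallback accepts that facial outcome and corrects it in the esterification. Setting out from 11, reduction with external hydride (NaBH4, CeCl3·7H2O, MeOH, −78 °C, Luche conditions) gives the 6-epi diol F5. Mitsunobu esterification of F5 with 2-acetoxybenzoic acid (PPh3, DIAD, THF) inverts C6 and comes back to the route at 14.

**Further compounds**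

F1 | step 2 | (R)-triethyl({3-methyl-3-[(1E)-3-methylbuta-1,3-dien-1-yl]cyclopent-1-en-1-yl}oxy)silane | C=C(C)/C=C/[C@@]1(C)CCC(O[Si](CC)(CC)CC)=C1
F2 | step 7 | (1R,2S,3R)-2-(1-hydroxy-3-methylbut-3-en-1-yl)-3-methyl-3-[(1E)-3-methylbuta-1,3-dien-1-yl]-1-(propan-2-yl)cyclopentan-1-ol (both C6 epimers) | C=C(C)/C=C/[C@@]1(C)CC[C@@](O)(C(C)C)[C@@H]1C(O)CC(C)=C
F3 | step 7 | (1R,2S,3R)-2-(1-hydroxy-3-methylbut-3-en-1-yl)-3-methyl-3-(3-methylbut-2-en-1-yl)-1-(propan-2-yl)cyclopentan-1-ol (both C6 epimers) | CC(C)=CC[C@@]1(C)CC[C@@](O)(C(C)C)[C@@H]1C(O)CC(C)=C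
F4 | step 7 | (3R,3aS,8aR)-6,8a-dimethyl-3-(propan-2-yl)-1,2,3,3a,4,5,8,8a-octahydroazulene-3,4-diol (both epimers at the secondary carbinol) | CC1=CC[C@@]2(C)CC[C@@](O)(C(C)C)[C@@H]2C(O)C1
F5 | step 8 | (3R,3aS,4R,8aR)-6,8a-dimethyl-3-(propan-2-yl)-1,2,3,3a,4,5,8,8a-octahydroazulene-3,4-diol | CC1=CC[C@@]2(C)CC[C@@](O)(C(C)C)[C@@H]2[C@H](O)C1
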